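A Ty curve that goes flat once Ux reads empty looks like a finished flask, but a flat curve may also be a balance, and the two react differently when Ty is taken out.

| flask | Ux | Ek | temperature | remark | time |
|---|---|---|---|---|---|
| noon | 0.80 M | 1.2 M | 0 °C | the very flask that is asked about, followed so far |  |
| midnight | 1.2 M | 1.2 M | −15 °C | run made earlier |  |
| flask | 0.80 M | 1.20 M | 0 °C |  | 4.0 h |

| run | time / min | Ty / % | Ux / % |
|---|---|---|---|
| noon | 20.0 | 40 | 35 |
| noon | 40.0 | 54 | 20 |
| noon | 90.0 | 69 | 8 |
| noon | 240 | 76 | 0 |
| midnight | 12.0 | 19 | 77 |
| midnight | 25.0 | 32 | 62 |
| midnight | 40.0 | 38 | 59 |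
| midnight | 50.0 | 41 | 48 |

(readings scatter by 2 percentage points)

- ochre: at 4.0 h raise the temperature by 10 K, then wait 2.0 h
- violet: change nothing and wait 2.0 h more
- green: at 4.0 h take out 90% of the Ty then present, then wait 2.0 h

- Ty taken out counts as made
- what was read earlier has a scatter of 2 percentage points, one standard deviation

* Ty, in percent of the Ux first charged, at 4.0 h
* the option that brings most further Ty ("none" if no option brings more than 2 percentage points) (ochre / violet / green / none)
* Ty present, with what was taken out counted in, in percent of the Ux first charged, after violet
* Ty present, with what was taken out counted in, in percent of the Ux first charged, after green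

The noon run is this flask, and at 240 min it reads Ty 76% and Ux 0%, so the reckoning here commits to 76% now and the same after violet. Ux is the limiting reagent. A share m = 24.0% of the charge is in neither form, and it already stood at 25.0% at 20.0 min. Suppose m is complex that has exchanged twice, and count turnovers: n, the Ek used per Ux charged, is Ty + 2m = 1.24, against 1.50 charged. So 0.208 M of Ek stands beside 0.608 M of Ty, and m has stopped growing with both partners present, which points to a reversible second exchange. With 0.192 M of twice-exchanged complex and 0.992 M of freed ligand, the balance quotient Q, (twice-exchanged × freed ligand)/(Ty × Ek), reads 1.51; it is the equilibrium constant as read.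

Green leaves 0.0608 M of Ty. If x of the twice-exchanged complex turns back until Q holds again, then (dz − x)(lig − x) = Q(rest + x)(Ek + x), which gives x = 0.104 M. That is a gain of 13 percentage points, for a total of 89.0%. The midnight run still holds 48% Ux at its last reading, so it gives no reading of Q at its own temperature, and ochre stays unreckoned here. The commitment to green rests on the reckoned gain of 13 points, with ochre left open.

The weak link is Q, which rests on one reading. Moving Ty by 2 points either way takes Q to 1.23 or 1.84, yet the gain stays at 13 points and 13 points.

The forecast, which parts from this reckoning on green, gives 76% now, 76.5% after violet, 76.5% after green and none as best, holding that “removing Ty cannot pull anything forward”.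

The flask gives 78.2% now, 78.9% after violet and 91.2% after green, and the best option is green, with a gain of 13 points against 5 points for ochre.

    Ux + Ek → Qe + Ty (k = 0.00110 M⁻¹ s⁻¹, Ea = 47.0 kJ mol⁻¹)
    Ty + Ek ⇌ Qe + Dz (K = 1.10, k = 0.00110 M⁻¹ s⁻¹, Ea = 66.0 kJ mol⁻¹, ΔH = −28.0 kJ mol⁻¹)
    (constants at 0 °C)

In this flask at the asked time, Ty + Ek ⇌ Qe + Dz relaxes with a half-life of 5.55 min, far shorter than the 4.0 h elapsed. Ek then goes by the step from Ux at 0.0083 of the forward rate of that exchange. A neighbour flask with 0.48 M of Ux has 2.50 equiv of Ek, and Q puts its Ty at 49.9%. That neighbour flask stands at 55.5% Ty.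

(The runs were computed on assumed constants, noise included.)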